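**Plan**

Labels: ring A is the methoxycyclohexenedione, ring B the cyclopentane, Ca the spiro carbon shared by rings A and B, Cb the spiro carbon shared by ring B and the pinane (pinane C2), C1′ the ring-B carbon bearing isopropyl, then C2′ and C3′ back to Cb.
Cuts, in retrosynthetic order: the enol ether O–CH3 bond; the C(CH3)–C(=O) bond of ring A beside Ca (Dieckmann); together the Ca–acyl and C1′–isopropyl bonds, leaving a Ca=C1′ cyclopentene ester; then Ca–C1′ (aldol) and Cb–C3′ (conjugate addition to a nopinylidene malonate).
Forward order: pinane ketone from (+)-α-pinene, quaternary Cb, ring B, isopropyl and acyl chain across Ca=C1′, ring A, methyl ether.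
Enabling feature: Ca and C1′ are neighbouring stereocentres of ring B, and the C(CH3)2-flanked carbonyl of ring A on Ca is trans to the isopropyl group on C1′; this is what anti addition of a carbon nucleophile (at C1′) and an acyl electrophile (at Ca) across a Ca=C1′ double bond leaves behind.
Stereochemistry: pinane C1 and C5 come from (+)-α-pinene; Cb from organocopper attack on the alkylidene malonate face opposite the gem-dimethyl bridge; C1′ from addition to the cyclopentene face away from the pinane bridgehead; Ca from acylation anti to isopropyl.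

Key step: step 10

Remark: trione 25 is drawn as the triketone although it should be largely enolised, and commercial (+)-α-pinene is taken as the (1R,5R) enantiomer of high enantiomeric purity.

**Route**

Step 1
Reactants: 1 (1R,5R)-(+)-α-pinene
Product: 4 (1R,5R)-(+)-β-pinene, via myrtenylpotassium 2 (not isolated), via dimethyl myrtenylboronate 3 (not isolated)
Conditions: n-BuLi, KOt-Bu, hexane, rt; B(OMe)3, Et2O, −78 °C; aq. HCl, 0 °C
Reagents that add atoms: none
Why: Metalation of the allylic methyl group by the n-BuLi/KOt-Bu superbase, borylation at the primary carbon and protonolysis of the allylboronate with allylic transposition (SE2′) should move the double bond to the exocyclic position against the thermodynamic preference, while C1 and C5 are not touched (allylic metalation–borylation–protodeboronation).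

Step 2
Reactants: 4 (1R,5R)-(+)-β-pinene
Product: 5 (1S,5R)-(−)-nopinone
Conditions: O3, CH2Cl2–MeOH, −78 °C; Me2S, −78 °C → rt
Reagents that add atoms: ozone, [O-][O+]=O
Why: Ozonolysis with reductive work-up cleaves the 1,1-disubstituted alkene to the ketone and formaldehyde and leaves both bridgehead centres as they are.

Step 3
Reactants: 5 (1S,5R)-(−)-nopinone; 6 dimethyl malonate
Product: 7 dimethyl 2-(6,6-dimethylbicyclo[3.1.1]heptan-2-ylidene)malonate
Conditions: TiCl4, pyridine, THF, 0 °C → rt
Reagents that add atoms: none
Why: The TiCl4–pyridine Knoevenagel condensation is the established way to join malonates to enolisable α-branched ketones because the titanium aldolate eliminates irreversibly, and no stereocentre is created.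

Step 4
Reactants: 7 dimethyl 2-(6,6-dimethylbicyclo[3.1.1]heptan-2-ylidene)malonate; 8 2-(2-bromoethyl)-1,3-dioxolane
Product: 10 dimethyl 2-{2-[2-(1,3-dioxolan-2-yl)ethyl]-6,6-dimethylbicyclo[3.1.1]heptan-2-yl}malonate, via dioxolanylethylmagnesium bromide 9 (not isolated)
Conditions: 8, Mg, THF, 20 °C; then CuBr·SMe2 (10 mol %), 7, THF, −30 → 0 °C; aq. NH4Cl
Reagents that add atoms: none
Why: Copper-catalysed conjugate addition of a Grignard reagent to a doubly activated tetrasubstituted alkene builds quaternary Cb, and the organocopper should attack from the face of the CH2 bridge, opposite the gem-dimethyl bridge (the usual bias of β-pinene-type exocyclic alkenes), so that the malonate carbon Ca ends up cis to the gem-dimethyl bridge.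

Step 5
Reactants: 10 dimethyl 2-{2-[2-(1,3-dioxolan-2-yl)ethyl]-6,6-dimethylbicyclo[3.1.1]heptan-2-yl}malonate
Product: 11 dimethyl 2-[6,6-dimethyl-2-(3-oxopropyl)bicyclo[3.1.1]heptan-2-yl]malonate
Conditions: 2 M HCl, THF, rt
Reagents that add atoms: water, O
Why: Aqueous acid hydrolyses the dioxolane (acetal deprotection) while the methyl esters and quaternary Cb are inert, so the aldehyde for ring closure is released without touching a stereocentre.

Step 6
Reactants: 11 dimethyl 2-[6,6-dimethyl-2-(3-oxopropyl)bicyclo[3.1.1]heptan-2-yl]malonate
Product: 13 spiro mesylate diester (ring B: Cb–Ca(CO2Me)2–C1′H(OMs)–C2′H2–C3′H2), via spiro cyclopentanol diester 12 (not isolated)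
Conditions: DBU (10 mol %), CH2Cl2, rt; then Et3N, MsCl, 0 °C
Reagents that add atoms: methanesulfonyl chloride, CS(=O)(=O)Cl
Why: Amine-catalysed intramolecular aldol addition of the malonate C–H to the aldehyde closes ring B (5-exo-trig, the neutral cyclic aldol being favoured under catalytic base), and mesylation through sulfene traps the hindered alcohol so that retro-aldol opening is shut off; the carbinol centre forms as a mixture and is removed in step 7.

Step 7
Reactants: 13 spiro mesylate diester
Product: 14 methyl spiro[pinane-2,5′-cyclopent-1′-ene]-1′-carboxylate (ring B: Cb–Ca(CO2Me)=C1′H–C2′H2–C3′H2)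
Conditions: LiCl, DMSO, 140 °C
Reagents that add atoms: none
Why: Krapcho demethylation by chloride gives a carboxylate that loses CO2 while the β-mesylate is expelled (from the ester enolate or in a Grob-type fragmentation), so dealkoxycarbonylation and elimination should give the conjugated Ca=C1′ ester in one operation, Cb having no hydrogen to offer.

Step 8
Reactants: 15 tert-butyl isobutyrate; 16 propionyl chloride
Product: 18 tert-butyl 2,2-dimethyl-3-oxopentanoate, via lithium enolate 17 (not isolated)
Conditions: LDA, THF, −78 °C; enolate added to 16, THF, −78 °C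
Reagents that add atoms: none
Why: C-acylation of a lithium ester enolate by an acid chloride (crossed Claisen condensation) gives the β-keto ester, which has no hydrogen between its carbonyl groups and so does not quench a second equivalent of enolate.

Step 9
Reactants: 18 tert-butyl 2,2-dimethyl-3-oxopentanoate
Product: 20 2,2-dimethyl-3-oxopentanoyl chloride, via 2,2-dimethyl-3-oxopentanoic acid 19 (not isolated)
Conditions: TFA, CH2Cl2, 0 °C; concentrate below 20 °C; (COCl)2, catalytic DMF, CH2Cl2, 0 °C
Reagents that add atoms: oxalyl chloride, ClC(=O)C(Cl)=O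
Why: Acidolysis of the tert-butyl ester avoids hydroxide and with it retro-Claisen cleavage, and the β-keto acid is chlorinated cold under Vilsmeier-type catalysis before it can decarboxylate.

Step 10
Reactants: 14 methyl spiro[pinane-2,5′-cyclopent-1′-ene]-1′-carboxylate; 21 isopropylmagnesium chloride; 20 2,2-dimethyl-3-oxopentanoyl chloride
Product: 24 spiro keto ester with CO2Me and the 2,2-dimethyl-3-oxopentanoyl group on Ca and isopropyl on C1′ trans to that acyl group, via silyl ketene acetal 22 (not isolated), via lithium enolate 23 (not isolated)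
Conditions: 21 (1.5 equiv), CuBr·SMe2 (10 mol %), Me3SiCl (2 equiv), THF, −78 → −30 °C; Et3N, pentane, filter, concentrate; MeLi (1.05 equiv), THF, 0 °C; then 20, −78 → 0 °C
Reagents that add atoms: none
Why: An isopropylcopper species formed from 21 and catalytic CuBr·SMe2 adds to the β-carbon C1′ of the enoate, Me3SiCl traps the enolate as silyl ketene acetal 22, MeLi cleaves the O–Si bond to give lithium enolate 23, and 23 attacks acid chloride 20 through carbon, so the C1′–isopropyl and Ca–acyl bonds form in one flask. The closest known reaction type is the copper-catalysed Grignard conjugate addition to cycloalkene esters followed by C-acylation of the regenerated ester enolate. No ring closes. C1′ is controlled by Cb: its bridgehead arm (pinane C1 with the dimethylcyclobutane) screens one face of the cyclopentene more than the C3 methylene arm does, so isopropyl should enter from the C3 side. Ca is controlled by the new isopropyl group next to it, the acid chloride approaching the exocyclic enolate from the opposite face, which places the C(CH3)2-bearing acyl group trans to isopropyl and leaves the ester as the future enone carbonyl. The step needs 1,4- over 1,2-addition (copper and Me3SiCl at an unhindered β-CH), C- over O-acylation (lithium ester enolate, acid chloride added cold) and the two facial selectivities; the first rests on a modest substrate bias and the second on a vicinal substituent.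

Step 11
Reactants: 24 spiro keto ester
Product: 25 spiro trione (ring A: Ca–C(=O)–CH(CH3)–C(=O)–C(CH3)2–C(=O)–Ca)
Conditions: KOt-Bu (2.2 equiv), THF, 0 °C → rt; aq. HCl
Reagents that add atoms: none
Why: Dieckmann (intramolecular Claisen) condensation of the only enolate available, that of the ethyl ketone, onto the methyl ester closes ring A as a six-membered ring and is driven by deprotonation of the 2-methyl-1,3-dione formed, while quaternary Ca cannot epimerise.

Step 12
Reactants: 25 spiro trione
Product: 26 CNP0307059.1
Conditions: Me2SO4, K2CO3, acetone, rt → 50 °C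
Reagents that add atoms: dimethyl sulfate, COS(=O)(=O)OC
Why: O-alkylation of the β-diketonate by a hard methylating agent gives the vinylogous ester, and the oxygen beside C(CH3)2 is much more accessible than the one beside Ca with its isopropyl and pinane neighbours, so methyl should go to the oxygen remote from Ca.

**Compound list**

1 | (1R,5R)-(+)-α-pinene | CC1=CC[C@@H]2C[C@H]1C2(C)C | starting material
2 | myrtenylpotassium (1 metalated at the C2 methyl group) | [K]CC1=CC[C@@H]2C[C@H]1C2(C)C | intermediate
3 | dimethyl myrtenylboronate (B(OMe)2 on the former methyl carbon of 1) | COB(OC)CC1=CC[C@@H]2C[C@H]1C2(C)C | intermediate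
4 | (1R,5R)-(+)-β-pinene | C=C1CC[C@@H]2C[C@H]1C2(C)C | intermediate
5 | (1S,5R)-(−)-nopinone, 6,6-dimethylbicyclo[3.1.1]heptan-2-one | O=C1CC[C@@H]2C[C@H]1C2(C)C | intermediate
6 | dimethyl malonate | COC(=O)CC(=O)OC | starting material
7 | dimethyl 2-(6,6-dimethylbicyclo[3.1.1]heptan-2-ylidene)malonate, bicyclic core as in 5 | COC(=O)C(C(=O)OC)=C1CC[C@@H]2C[C@H]1C2(C)C | intermediate
8 | 2-(2-bromoethyl)-1,3-dioxolane | BrCCC1OCCO1 | starting material
9 | [2-(1,3-dioxolan-2-yl)ethyl]magnesium bromide | Br[Mg]CCC1OCCO1 | intermediate
10 | dimethyl 2-{2-[2-(1,3-dioxolan-2-yl)ethyl]-6,6-dimethylbicyclo[3.1.1]heptan-2-yl}malonate; at Cb the malonate carbon is cis to the gem-dimethyl bridge, the side chain cis to the CH2 bridge | COC(=O)C(C(=O)OC)[C@@]1(CCC3OCCO3)CC[C@@H]2C[C@H]1C2(C)C | intermediate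
11 | dimethyl 2-[6,6-dimethyl-2-(3-oxopropyl)bicyclo[3.1.1]heptan-2-yl]malonate, Cb as in 10 | COC(=O)C(C(=O)OC)[C@@]1(CCC=O)CC[C@@H]2C[C@H]1C2(C)C | intermediate
12 | spiro cyclopentanol diester, ring B Cb–Ca(CO2Me)2–C1′H(OH)–C2′H2–C3′H2 spiro at pinane C2, Ca cis to the gem-dimethyl bridge, C1′ epimers | COC(=O)C3(C(=O)OC)C(O)CC[C@@]31CC[C@@H]2C[C@H]1C2(C)C | intermediate
13 | spiro mesylate diester, the methanesulfonate of 12 | COC(=O)C3(C(=O)OC)C(OS(C)(=O)=O)CC[C@@]31CC[C@@H]2C[C@H]1C2(C)C | intermediate
14 | methyl spiro[pinane-2,5′-cyclopent-1′-ene]-1′-carboxylate, ring B Cb–Ca(CO2Me)=C1′H–C2′H2–C3′H2, Ca cis to the gem-dimethyl bridge | COC(=O)C3=CCC[C@@]31CC[C@@H]2C[C@H]1C2(C)C | intermediate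
15 | tert-butyl isobutyrate | CC(C)C(=O)OC(C)(C)C | starting material
16 | propionyl chloride | CCC(Cl)=O | starting material
17 | lithium enolate of tert-butyl isobutyrate | CC(C)=C(O[Li])OC(C)(C)C | intermediate
18 | tert-butyl 2,2-dimethyl-3-oxopentanoate | CCC(=O)C(C)(C)C(=O)OC(C)(C)C | intermediate
19 | 2,2-dimethyl-3-oxopentanoic acid | CCC(=O)C(C)(C)C(O)=O | intermediate
20 | 2,2-dimethyl-3-oxopentanoyl chloride | CCC(=O)C(C)(C)C(Cl)=O | intermediate
21 | isopropylmagnesium chloride | CC(C)[Mg]Cl | starting material
22 | trimethylsilyl ketene acetal of the conjugate adduct, isopropyl on C1′ on the face of pinane C3, exocyclic Ca=C(OMe)OSiMe3 | COC(O[Si](C)(C)C)=C3[C@@H](C(C)C)CC[C@@]31CC[C@@H]2C[C@H]1C2(C)C | intermediate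
23 | lithium ester enolate corresponding to 22 | COC(O[Li])=C3[C@@H](C(C)C)CC[C@@]31CC[C@@H]2C[C@H]1C2(C)C | intermediate
24 | spiro keto ester: Ca bears CO2Me and C(=O)C(CH3)2C(=O)CH2CH3, C1′ bears isopropyl trans to that acyl group and cis to CO2Me | CCC(=O)C(C)(C)C(=O)[C@]3(C(=O)OC)[C@@H](C(C)C)CC[C@@]31CC[C@@H]2C[C@H]1C2(C)C | intermediate
25 | spiro trione, ring A Ca–C(=O)–CH(CH3)–C(=O)–C(CH3)2–C(=O)–Ca, ring B and pinane as in 24 | O=C1C(C)C(=O)[C@@]2(C(=O)C1(C)C)[C@@H](C(C)C)CC[C@@]21CC[C@@H]2C[C@H]1C2(C)C | intermediate
26 | CNP0307059.1, methyl enol ether of 25 at the oxygen beside C(CH3)2; Ca R, C1′ R, Cb R, pinane C1 S, pinane C5 R | COC1=C(C)C(=O)[C@@]2(C(=O)C1(C)C)[C@@H](C(C)C)CC[C@@]21CC[C@@H]2C[C@H]1C2(C)C | target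

**Count**

Total steps: 12. Longest linear sequence: 10 steps (steps 1–7 and 10–12); steps 8 and 9 form the two-step side branch to acid chloride 20.

**Steps most likely to fail**

Step 10. C-acylation of the very hindered enolate 23 may be outrun by proton transfer from the ethyl ketone of 20 or by O-acylation, so that only the plain conjugate adduct is recovered after work-up. The fallback lowers the oxidation level of the electrophile and replaces the basic enolate by a Lewis-acid-mediated addition. It sets out from 14 and 20. Reduction of 20 with Bu3SnH and catalytic Pd(PPh3)4 should give 2,2-dimethyl-3-oxopentanal F1. Silyl ketene acetal 22, made from 14 as in the first stage of step 10, is then combined with F1 and TiCl4 in CH2Cl2 at −78 °C (Mukaiyama aldol addition, again anti to isopropyl) to give the β-hydroxy ester F2 as carbinol epimers. Oxidation of F2 with Dess–Martin periodinane comes back to the route at 24.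

Step 6. The aldol equilibrium may lie on the side of open aldehyde 11, because ring closure makes a fully substituted Ca next to quaternary Cb, and mesylation may then trap too little of 12. The fallback closes ring B by irreversible alkylation and sets out from 11. NaBH4 in MeOH at 0 °C should give the primary alcohol F3, and I2, PPh3 and imidazole the iodide F4. NaH in THF–DMF cyclises the malonate anion onto the iodide (5-exo-tet) to the spiro cyclopentane diester F5. Krapcho dealkoxycarbonylation (LiCl, wet DMSO, 150 °C) gives the monoester F6. LDA followed by PhSeBr gives the α-phenylselanyl ester F7, and H2O2 oxidation with syn elimination of the selenoxide towards C1′, the only side with β-hydrogens, comes back to the route at 14.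

Step 12. Methylation may be shared between the two enolate oxygens or go to carbon C4, giving the regioisomeric enol ether or a C-methylated trione. The fallback replaces kinetic alkylation of the enolate by acid-catalysed enol ether formation under equilibrating conditions. From 25, HC(OMe)3 and MeOH with catalytic TsOH at rt let methanol add to the less hindered carbonyl carbon and let the two vinylogous esters interconvert, so the less strained isomer should accumulate and carbon alkylation is excluded. It sets out from 25 and comes back at 26 without a new compound.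

**Further compounds**

F1 | step 10 | 2,2-dimethyl-3-oxopentanal | CCC(=O)C(C)(C)C=O
F2 | step 10 | β-hydroxy ester, Ca bearing CO2Me and CH(OH)C(CH3)2C(=O)CH2CH3, carbinol epimers | CCC(=O)C(C)(C)C(O)[C@]3(C(=O)OC)[C@@H](C(C)C)CC[C@@]31CC[C@@H]2C[C@H]1C2(C)C
F3 | step 6 | dimethyl 2-[2-(3-hydroxypropyl)-6,6-dimethylbicyclo[3.1.1]heptan-2-yl]malonate | COC(=O)C(C(=O)OC)[C@@]1(CCCO)CC[C@@H]2C[C@H]1C2(C)C
F4 | step 6 | dimethyl 2-[2-(3-iodopropyl)-6,6-dimethylbicyclo[3.1.1]heptan-2-yl]malonate | COC(=O)C(C(=O)OC)[C@@]1(CCCI)CC[C@@H]2C[C@H]1C2(C)C
F5 | step 6 | spiro cyclopentane diester, ring B Cb–Ca(CO2Me)2–C1′H2–C2′H2–C3′H2 | COC(=O)C3(C(=O)OC)CCC[C@@]31CC[C@@H]2C[C@H]1C2(C)C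
F6 | step 6 | spiro cyclopentane monoester, Ca epimers | COC(=O)C3CCC[C@@]31CC[C@@H]2C[C@H]1C2(C)C
F7 | step 6 | α-phenylselanyl ester of F6 | COC(=O)C3([Se]c4ccccc4)CCC[C@@]31CC[C@@H]2C[C@H]1C2(C)C
F0 | step 12 | none | none
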